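The route rests on cutting the bond between C2 of the oxolane ring and the ipso carbon of one 4-hydroxy-3,5-dimethoxyphenyl ring. Unprotected 2,6-dimethoxyphenol is joined through its para carbon to the cyclic oxocarbenium ion released from a (3S,4S,5R)-5-aryl-3,4-bis(benzyloxymethyl)oxolan-2-ol; the same operation sets C2, trans to the C3 side chain. The step exploits the acetal oxidation level of C2 beside the ring oxygen, the nucleophilic para carbon of a phenol ring whose ortho positions carry methoxy groups, and the twofold axis through O1 and the C3–C4 bond, which makes both aryl–carbon bonds equivalent. The lactol comes from an Evans syn-aldol/lactonization of a succinate imide and an anti α-benzyloxymethylation.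

Key step: step 8

Remark: compounds 1, 2, 4, 12 and 16 are taken as purchasable; lactol 15 is used as its mixture of C2 epimers, since C2 becomes planar in the key step.

Step 1
Reactants: 1 (R)-4-benzyl-1,3-oxazolidin-2-one; 2 methyl 4-chloro-4-oxobutanoate
Product: 3 methyl 4-[(4R)-4-benzyl-2-oxo-1,3-oxazolidin-3-yl]-4-oxobutanoate
Conditions: Et3N, DMAP (cat.), CH2Cl2, 0 °C → rt
Reagents that add atoms: none
Why: N-acylation of the oxazolidinone by the acid chloride under nucleophilic catalysis should give the imide without touching the methyl ester; no stereocentre is formed.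

Step 2
Reactants: 3 methyl 4-[(4R)-4-benzyl-2-oxo-1,3-oxazolidin-3-yl]-4-oxobutanoate; 4 4-(benzyloxy)-3,5-dimethoxybenzaldehyde
Product: 7 (4R)-4-benzyl-3-{(2R,3R)-2-[4-(benzyloxy)-3,5-dimethoxyphenyl]-5-oxooxolane-3-carbonyl}-1,3-oxazolidin-2-one, via Z-boron enolate 5 (not isolated), via syn-aldol hydroxy ester 6 (not isolated)
Conditions: Bu2BOTf, i-Pr2NEt, CH2Cl2, 0 °C; 4, −78 → 0 °C; H2O2, MeOH/pH 7 buffer, 0 °C; then PPTS (cat.), CH2Cl2, rt
Reagents that add atoms: none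
Why: Evans syn-aldol reaction, in which the Z-boron enolate adds through a chair transition state on the enolate face left open by the (R)-benzyl group of the auxiliary, should set both new stereocentres (R at the α-carbon, R at the carbinol), and the γ-hydroxy ester should then lactonize to the 2,3-trans lactone with loss of methanol.

Step 3
Reactants: 7 (4R)-4-benzyl-3-{(2R,3R)-2-[4-(benzyloxy)-3,5-dimethoxyphenyl]-5-oxooxolane-3-carbonyl}-1,3-oxazolidin-2-one
Product: 9 (2R,3R)-2-[4-(benzyloxy)-3,5-dimethoxyphenyl]-5-oxooxolane-3-carboxylic acid, via peroxy acid 8 (not isolated)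
Conditions: LiOH, H2O2, THF/H2O, 0 °C; Na2SO3; then HCl to pH 2
Reagents that add atoms: hydrogen peroxide (as LiOOH), OO
Why: Hydroperoxide cleavage of the N-acyloxazolidinone at the exocyclic carbonyl, sulfite reduction of the peroxy acid and acidification (which recloses any opened lactone) should give the acid with both stereocentres retained.

Step 4
Reactants: 9 (2R,3R)-2-[4-(benzyloxy)-3,5-dimethoxyphenyl]-5-oxooxolane-3-carboxylic acid
Product: 10 (4S,5R)-5-[4-(benzyloxy)-3,5-dimethoxyphenyl]-4-(hydroxymethyl)oxolan-2-one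
Conditions: BH3·SMe2, THF, 0 °C → rt; MeOH, then aqueous work-up
Reagents that add atoms: none
Why: Chemoselective borane reduction, which takes the carboxylic acid through an acyloxyborane much faster than it attacks the γ-lactone, should give the primary alcohol under non-basic conditions that leave the stereocentres untouched.

Step 5
Reactants: 10 (4S,5R)-5-[4-(benzyloxy)-3,5-dimethoxyphenyl]-4-(hydroxymethyl)oxolan-2-one
Product: 11 (4S,5R)-4-[(benzyloxy)methyl]-5-[4-(benzyloxy)-3,5-dimethoxyphenyl]oxolan-2-one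
Conditions: BnOC(=NH)CCl3, TfOH (cat.), CH2Cl2/cyclohexane, 0 °C → rt
Reagents that add atoms: benzyl 2,2,2-trichloroacetimidate, ClC(Cl)(Cl)C(=N)OCc1ccccc1
Why: Acid-catalysed O-benzylation with the trichloroacetimidate should protect the primary alcohol without forming an alkoxide, so translactonization onto the lactone carbonyl is avoided.

Step 6
Reactants: 11 (4S,5R)-4-[(benzyloxy)methyl]-5-[4-(benzyloxy)-3,5-dimethoxyphenyl]oxolan-2-one; 12 benzyl chloromethyl ether
Product: 14 (3S,4S,5R)-3,4-bis[(benzyloxy)methyl]-5-[4-(benzyloxy)-3,5-dimethoxyphenyl]oxolan-2-one, via lithium enolate 13 (not isolated)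
Conditions: LiN(i-Pr)2, THF, −78 °C; 12, −78 → −40 °C
Reagents that add atoms: none
Why: Alkylation of the lactone lithium enolate by the reactive chloromethyl ether should take place on the face anti to the C4 benzyloxymethyl group, setting C3 as S (3,4-trans) and completing the all-trans lactone.

Step 7
Reactants: 14 (3S,4S,5R)-3,4-bis[(benzyloxy)methyl]-5-[4-(benzyloxy)-3,5-dimethoxyphenyl]oxolan-2-one
Product: 15 (3S,4S,5R)-3,4-bis[(benzyloxy)methyl]-5-[4-(benzyloxy)-3,5-dimethoxyphenyl]oxolan-2-ol (both C2 epimers)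
Conditions: i-Bu2AlH, CH2Cl2, −78 °C; aqueous potassium sodium tartrate
Reagents that add atoms: none
Why: Partial hydride reduction of the lactone at −78 °C should stop at the aluminium hemiacetal and give the lactol on work-up, with C3, C4 and C5 untouched and C2 formed as an inconsequential epimer mixture.

Step 8
Reactants: 15 (3S,4S,5R)-3,4-bis[(benzyloxy)methyl]-5-[4-(benzyloxy)-3,5-dimethoxyphenyl]oxolan-2-ol; 16 2,6-dimethoxyphenol
Product: 18 4-{(2R,3S,4S,5R)-3,4-bis[(benzyloxy)methyl]-5-[4-(benzyloxy)-3,5-dimethoxyphenyl]oxolan-2-yl}-2,6-dimethoxyphenol, via oxocarbenium ion 17 (not isolated)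
Conditions: 16 (3 equiv), BF3·OEt2 (2 equiv), 4 Å MS, CH2Cl2, −78 → −30 °C; NaHCO3 (aq)
Reagents that add atoms: none
Why: BF3·OEt2 ionizes the lactol to the five-membered oxocarbenium ion 17, which is attacked by C4 of 2,6-dimethoxyphenol (para to OH) and rearomatizes by proton loss, a Friedel–Crafts C-arylation. The closest known reaction type is the Lewis-acid C-arylation of furanose-type lactols and 2-alkoxyoxolanes with electron-rich phenols, as used for aryl C-glycosides. No ring is closed in this step; the oxolane ring is already present and only the exocyclic aryl–C2 bond forms. The new stereocentre C2 is controlled by the neighbouring C3 benzyloxymethyl group: the arene should add to the face of C2 anti to it, giving the 2,3-trans and hence all-trans (2R,3S,4S,5R) oxolane, which is also the thermodynamically favoured isomer should the benzylic C2–O bond ionize reversibly. The step needs para-regioselectivity on the phenol and C- over O-arylation; the para-directing free OH, the unhindered C4 between two CH positions and the acid-promoted O-to-C migration of any aryl acetal should secure this. Excess phenol and low temperature should suppress opening of the product to diarylmethanes.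

Step 9
Reactants: 18 4-{(2R,3S,4S,5R)-3,4-bis[(benzyloxy)methyl]-5-[4-(benzyloxy)-3,5-dimethoxyphenyl]oxolan-2-yl}-2,6-dimethoxyphenol
Product: 19 4,4'-[(2R,3S,4S,5R)-3,4-bis(hydroxymethyl)oxolane-2,5-diyl]bis(2,6-dimethoxyphenol)
Conditions: H2 (1 atm), Pd/C, EtOAc/MeOH, rt
Reagents that add atoms: none
Why: Hydrogenolysis of the aryl benzyl ether and the two alkyl benzyl ethers over Pd/C under neutral conditions should release the second phenol and both primary alcohols without touching the four stereocentres.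

Compound list
1 | (R)-4-benzyl-1,3-oxazolidin-2-one | O=C1N[C@H](Cc2ccccc2)CO1 | starting material
2 | methyl 4-chloro-4-oxobutanoate | COC(=O)CCC(=O)Cl | starting material
3 | methyl 4-[(4R)-4-benzyl-2-oxo-1,3-oxazolidin-3-yl]-4-oxobutanoate | COC(=O)CCC(=O)N1C(=O)OC[C@H]1Cc1ccccc1 | intermediate
4 | 4-(benzyloxy)-3,5-dimethoxybenzaldehyde | COc1cc(C=O)cc(OC)c1OCc1ccccc1 | starting material
5 | Z-dibutylboron enolate of 3 | CCCCB(CCCC)O/C(=C\CC(=O)OC)N1C(=O)OC[C@H]1Cc1ccccc1 | intermediate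
6 | methyl (3R)-3-{(R)-[4-(benzyloxy)-3,5-dimethoxyphenyl](hydroxy)methyl}-4-[(4R)-4-benzyl-2-oxo-1,3-oxazolidin-3-yl]-4-oxobutanoate | O[C@@H](c1cc(OC)c(OCc2ccccc2)c(OC)c1)[C@H](C(=O)N1C(=O)OC[C@H]1Cc1ccccc1)CC(=O)OC | intermediate
7 | (4R)-4-benzyl-3-{(2R,3R)-2-[4-(benzyloxy)-3,5-dimethoxyphenyl]-5-oxooxolane-3-carbonyl}-1,3-oxazolidin-2-one | O=C1O[C@@H](c2cc(OC)c(OCc3ccccc3)c(OC)c2)[C@H](C(=O)N2C(=O)OC[C@H]2Cc2ccccc2)C1 | intermediate
8 | (2R,3R)-2-[4-(benzyloxy)-3,5-dimethoxyphenyl]-5-oxooxolane-3-carboperoxoic acid | O=C1O[C@@H](c2cc(OC)c(OCc3ccccc3)c(OC)c2)[C@H](C(=O)OO)C1 | intermediate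
9 | (2R,3R)-2-[4-(benzyloxy)-3,5-dimethoxyphenyl]-5-oxooxolane-3-carboxylic acid | O=C1O[C@@H](c2cc(OC)c(OCc3ccccc3)c(OC)c2)[C@H](C(=O)O)C1 | intermediate
10 | (4S,5R)-5-[4-(benzyloxy)-3,5-dimethoxyphenyl]-4-(hydroxymethyl)oxolan-2-one | O=C1O[C@@H](c2cc(OC)c(OCc3ccccc3)c(OC)c2)[C@H](CO)C1 | intermediate
11 | (4S,5R)-4-[(benzyloxy)methyl]-5-[4-(benzyloxy)-3,5-dimethoxyphenyl]oxolan-2-one | O=C1O[C@@H](c2cc(OC)c(OCc3ccccc3)c(OC)c2)[C@H](COCc2ccccc2)C1 | intermediate
12 | benzyl chloromethyl ether | ClCOCc1ccccc1 | starting material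
13 | lithium enolate of 11 | [Li+].[O-]C1O[C@@H](c2cc(OC)c(OCc3ccccc3)c(OC)c2)[C@H](COCc2ccccc2)C=1 | intermediate
14 | (3S,4S,5R)-3,4-bis[(benzyloxy)methyl]-5-[4-(benzyloxy)-3,5-dimethoxyphenyl]oxolan-2-one | O=C1O[C@@H](c2cc(OC)c(OCc3ccccc3)c(OC)c2)[C@H](COCc2ccccc2)[C@H]1COCc1ccccc1 | intermediate
15 | (3S,4S,5R)-3,4-bis[(benzyloxy)methyl]-5-[4-(benzyloxy)-3,5-dimethoxyphenyl]oxolan-2-ol (both C2 epimers) | OC1O[C@@H](c2cc(OC)c(OCc3ccccc3)c(OC)c2)[C@H](COCc2ccccc2)[C@H]1COCc1ccccc1 | intermediate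
16 | 2,6-dimethoxyphenol | COc1cccc(OC)c1O | starting material
17 | cyclic oxocarbenium ion from 15 (C2=O1 cation, C3, C4 and C5 as in 15) | [CH]1=[O+][C@@H](c2cc(OC)c(OCc3ccccc3)c(OC)c2)[C@H](COCc2ccccc2)[C@H]1COCc1ccccc1 | intermediate
18 | 4-{(2R,3S,4S,5R)-3,4-bis[(benzyloxy)methyl]-5-[4-(benzyloxy)-3,5-dimethoxyphenyl]oxolan-2-yl}-2,6-dimethoxyphenol | COc1cc([C@@H]2O[C@@H](c3cc(OC)c(OCc4ccccc4)c(OC)c3)[C@H](COCc3ccccc3)[C@H]2COCc2ccccc2)cc(OC)c1O | intermediate
19 | 4,4'-[(2R,3S,4S,5R)-3,4-bis(hydroxymethyl)oxolane-2,5-diyl]bis(2,6-dimethoxyphenol) | COc1cc([C@@H]2O[C@@H](c3cc(OC)c(O)c(OC)c3)[C@H](CO)[C@H]2CO)cc(OC)c1O | target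

Total step count: 9. Longest linear sequence: 9 steps (1 → 3 → 7 → 9 → 10 → 11 → 14 → 15 → 18 → 19).

Steps most likely to fail

Step 8. The oxocarbenium ion may attack the phenol at the carbon ortho to a methoxy group instead of the para carbon, and the product's benzylic C–O bonds may open under the Lewis acid and be arylated a second time. The fallback fixes the regiochemistry with an aryl–metal reagent and sets out from lactone 14. Commercial 4-bromo-2,6-dimethoxyphenol is benzylated (BnBr, K2CO3, DMF) to 2-(benzyloxy)-5-bromo-1,3-dimethoxybenzene F1. Bromine–lithium exchange (n-BuLi, THF, −78 °C) gives [4-(benzyloxy)-3,5-dimethoxyphenyl]lithium F2, which adds to the carbonyl of 14 to give the cyclic hemiketal (3S,4S,5R)-3,4-bis[(benzyloxy)methyl]-2,5-bis[4-(benzyloxy)-3,5-dimethoxyphenyl]oxolan-2-ol F3. Ionic reduction (Et3SiH, BF3·OEt2, CH2Cl2, −78 → 0 °C) should deliver hydride anti to the C3 group, and the 2,3-cis isomer formed first should equilibrate under BF3·OEt2 to the all-trans (2R,3S,4S,5R)-3,4-bis[(benzyloxy)methyl]-2,5-bis[4-(benzyloxy)-3,5-dimethoxyphenyl]oxolane F4. Hydrogenolysis under the conditions of step 9 brings the route back at 19.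

Step 6. Proton transfer between product and enolate may lead to double alkylation or to elimination of benzyl oxide from the product enolate, and C-alkylation by the chloromethyl ether may be slow. The fallback replaces the alkylation by an aldol reaction and sets out from 11. The enolate (LiN(i-Pr)2, THF, −78 °C) is treated with gaseous formaldehyde to give, again anti to the C4 group, (3S,4S,5R)-4-[(benzyloxy)methyl]-5-[4-(benzyloxy)-3,5-dimethoxyphenyl]-3-(hydroxymethyl)oxolan-2-one F5. Acid-catalysed benzylation as in step 5 brings the route back at 14.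

Step 9. The two alkyl benzyl ethers cleave slowly, so reductive opening of the benzylic C2–O and C5–O bonds of the oxolane may compete. The fallback carries both primary alcohols as silyl ethers and sets out from 10.
- Silylation (t-BuPh2SiCl, imidazole, CH2Cl2) gives (4S,5R)-5-[4-(benzyloxy)-3,5-dimethoxyphenyl]-4-{[(tert-butyldiphenylsilyl)oxy]methyl}oxolan-2-one F6.
- Enolate hydroxymethylation (LiN(i-Pr)2, gaseous formaldehyde, THF, −78 °C) gives (3S,4S,5R)-5-[4-(benzyloxy)-3,5-dimethoxyphenyl]-4-{[(tert-butyldiphenylsilyl)oxy]methyl}-3-(hydroxymethyl)oxolan-2-one F7.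
- A second silylation gives (3S,4S,5R)-5-[4-(benzyloxy)-3,5-dimethoxyphenyl]-3,4-bis{[(tert-butyldiphenylsilyl)oxy]methyl}oxolan-2-one F8.
- Reduction with i-Bu2AlH at −78 °C gives (3S,4S,5R)-5-[4-(benzyloxy)-3,5-dimethoxyphenyl]-3,4-bis{[(tert-butyldiphenylsilyl)oxy]methyl}oxolan-2-ol F9.
- Arylation with 16 under the conditions of step 8 gives 4-{(2R,3S,4S,5R)-5-[4-(benzyloxy)-3,5-dimethoxyphenyl]-3,4-bis{[(tert-butyldiphenylsilyl)oxy]methyl}oxolan-2-yl}-2,6-dimethoxyphenol F10.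
- Desilylation (Bu4NF, AcOH, THF) gives 4-{(2R,3S,4S,5R)-5-[4-(benzyloxy)-3,5-dimethoxyphenyl]-3,4-bis(hydroxymethyl)oxolan-2-yl}-2,6-dimethoxyphenol F11.
- A brief hydrogenolysis of the single, fast-cleaving aryl benzyl ether (H2, Pd/C, EtOAc) brings the route back at 19.

Further compounds
F1 | step 8 | 2-(benzyloxy)-5-bromo-1,3-dimethoxybenzene | COc1cc(Br)cc(OC)c1OCc1ccccc1
F2 | step 8 | [4-(benzyloxy)-3,5-dimethoxyphenyl]lithium | [Li]c1cc(OC)c(OCc2ccccc2)c(OC)c1
F3 | step 8 | (3S,4S,5R)-3,4-bis[(benzyloxy)methyl]-2,5-bis[4-(benzyloxy)-3,5-dimethoxyphenyl]oxolan-2-ol (both C2 epimers) | OC1(c2cc(OC)c(OCc3ccccc3)c(OC)c2)O[C@@H](c2cc(OC)c(OCc3ccccc3)c(OC)c2)[C@H](COCc2ccccc2)[C@H]1COCc1ccccc1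
F4 | step 8 | (2R,3S,4S,5R)-3,4-bis[(benzyloxy)methyl]-2,5-bis[4-(benzyloxy)-3,5-dimethoxyphenyl]oxolane | COc1cc([C@@H]2O[C@@H](c3cc(OC)c(OCc4ccccc4)c(OC)c3)[C@H](COCc3ccccc3)[C@H]2COCc2ccccc2)cc(OC)c1OCc1ccccc1
F5 | step 6 | (3S,4S,5R)-4-[(benzyloxy)methyl]-5-[4-(benzyloxy)-3,5-dimethoxyphenyl]-3-(hydroxymethyl)oxolan-2-one | O=C1O[C@@H](c2cc(OC)c(OCc3ccccc3)c(OC)c2)[C@H](COCc2ccccc2)[C@H]1CO
F6 | step 9 | (4S,5R)-5-[4-(benzyloxy)-3,5-dimethoxyphenyl]-4-{[(tert-butyldiphenylsilyl)oxy]methyl}oxolan-2-one | O=C1O[C@@H](c2cc(OC)c(OCc3ccccc3)c(OC)c2)[C@H](CO[Si](c2ccccc2)(c2ccccc2)C(C)(C)C)C1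
F7 | step 9 | (3S,4S,5R)-5-[4-(benzyloxy)-3,5-dimethoxyphenyl]-4-{[(tert-butyldiphenylsilyl)oxy]methyl}-3-(hydroxymethyl)oxolan-2-one | O=C1O[C@@H](c2cc(OC)c(OCc3ccccc3)c(OC)c2)[C@H](CO[Si](c2ccccc2)(c2ccccc2)C(C)(C)C)[C@H]1CO
F8 | step 9 | (3S,4S,5R)-5-[4-(benzyloxy)-3,5-dimethoxyphenyl]-3,4-bis{[(tert-butyldiphenylsilyl)oxy]methyl}oxolan-2-one | O=C1O[C@@H](c2cc(OC)c(OCc3ccccc3)c(OC)c2)[C@H](CO[Si](c2ccccc2)(c2ccccc2)C(C)(C)C)[C@H]1CO[Si](c1ccccc1)(c1ccccc1)C(C)(C)C
F9 | step 9 | (3S,4S,5R)-5-[4-(benzyloxy)-3,5-dimethoxyphenyl]-3,4-bis{[(tert-butyldiphenylsilyl)oxy]methyl}oxolan-2-ol (both C2 epimers) | OC1O[C@@H](c2cc(OC)c(OCc3ccccc3)c(OC)c2)[C@H](CO[Si](c2ccccc2)(c2ccccc2)C(C)(C)C)[C@H]1CO[Si](c1ccccc1)(c1ccccc1)C(C)(C)C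
F10 | step 9 | 4-{(2R,3S,4S,5R)-5-[4-(benzyloxy)-3,5-dimethoxyphenyl]-3,4-bis{[(tert-butyldiphenylsilyl)oxy]methyl}oxolan-2-yl}-2,6-dimethoxyphenol | COc1cc([C@@H]2O[C@@H](c3cc(OC)c(OCc4ccccc4)c(OC)c3)[C@H](CO[Si](c3ccccc3)(c3ccccc3)C(C)(C)C)[C@H]2CO[Si](c2ccccc2)(c2ccccc2)C(C)(C)C)cc(OC)c1O
F11 | step 9 | 4-{(2R,3S,4S,5R)-5-[4-(benzyloxy)-3,5-dimethoxyphenyl]-3,4-bis(hydroxymethyl)oxolan-2-yl}-2,6-dimethoxyphenol | COc1cc([C@@H]2O[C@@H](c3cc(OC)c(OCc4ccccc4)c(OC)c3)[C@H](CO)[C@H]2CO)cc(OC)c1O
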